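The earlier runs and the new flask are simulated on assumed constants, noise included.

- Decide first to stop following the curves point by point. Replace the flat late stretch of a run by its mean, and call that mean of J (the product), in percent of the E (substrate) charged, the plateau share S.

| flask | E | X | temperature | remark | time |
|---|---|---|---|---|---|
| amber | 0.34 M (fed, over 8.0 min) | 1 mol% | 10 °C | run made earlier |  |
| teal | 0.75 M (fed, over 8.0 min) | 1 mol% | 25 °C | run made earlier |  |
| south-east | 0.50 M | 1 mol% | 25 °C | everything together at the start | 60 min |
| north-west | 0.50 M (fed, over 8.0 min) | 1 mol% | 25 °C |  | 30 min |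

- amber (time / min: J / %): 15.0: 7.8; 30.0: 12.2; 40.0: 14.7; 60.0: 12.2; 80.0: 14.8
- teal (time / min: J / %): 8.00: 9.7; 15.0: 18.3; 20.0: 18.5; 30.0: 16.9; 40.0: 17.7

(scatter of a reading: 1 percentage point)

- the flask that ends with the higher amount of J, in percent of the E charged, or "neither" when 2 percentage points or less lies between them (south-east / north-west / neither)
- final J, as a percentage of the E charged, in south-east
- final J, as a percentage of the E charged, in north-west

- Before computing S, ask what each setting could do to it. Take time first: teal is flat by 15.0 min, earlier than the 30 min of north-west, so I expect no gain from the length of either flask.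
- Temperature may matter: amber's mean from 30.0 min on is 13.5 %, but amber differs from teal in charge as well. Both new flasks stand at 25 °C, as teal did.
- The feed is the assumption. North-west copies teal's 8.0 min feed and south-east has none, and I assume the plateau is a balance reached with or without the feed (thermodynamic control).
- The charge is the weak point: teal had 0.75 M and the new flasks have less, 0.50 M. A share proportional to charge would give 11.9 %, but in both flasks alike.
- Now the number: teal's mean J from 15.0 min on, the plateau share, is 17.8 %, 4.3 percentage points above amber's. The reading at 30.0 min departs from it by 0.95 points, less than the scatter of 1 point, so the mean is a fair stand-in. My reckoning puts both flasks at S, hence neither.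
- The forecast differs: south-east, with 23 % (17 % to 29 %) in south-east and 13 % (10.5 % to 17 %) in north-west, warning: “This assumes clock-type death, which is inferred, not proven”.
- The answer is neither: south-east ends at 18.1 % and north-west at 18.1 %, 0.23 points above S, and the feed changes nothing in north-west's J.

    G ⇌ E (k = 0.256 min⁻¹, Ea = 78.0 kJ mol⁻¹)
    J ⇌ G (K = 2.60, k = 0.217 min⁻¹, Ea = 93.0 kJ mol⁻¹, ΔH = −24.0 kJ mol⁻¹)
    2 X ⇌ D (K = 68.0 M⁻¹, k = 29.8 M⁻¹ min⁻¹, Ea = 59.0 kJ mol⁻¹, ΔH = −65.0 kJ mol⁻¹)
    E + X ⇌ J + X, rate k4*[E]*[X] forward; the back reaction follows from the equilibrium constant (K = 0.518, k = 11.4 M⁻¹ min⁻¹, Ea = 40.0 kJ mol⁻¹, ΔH = −20.0 kJ mol⁻¹)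
    (constants at 25 °C)

- Carry S to a repeat of south-east at 0 °C. The line through amber's mean and S, with the difference in charge set aside, gives 10.6 %, and that flask ends with J at 10.4 %, beside E at 11.4 % and the other product G at 78.1 %.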